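Find the nucleophile charge that brings this flask to the asked part of reacted electrophile.

electrophile 5.0 mM; time 10 s

    electrophile + nucleophile → acid set free + product (k1 = 6.5 M⁻¹ s⁻¹)
    electrophile + acid set free ⇌ idle adduct, settled at all times (K2 = 7200 M⁻¹)
    nucleophile + acid set free ⇌ protonated nucleophile, settled at all times (K3 = 5.0 × 10⁵ M⁻¹)
    nucleophile ⇌ dormant form (K4 = 0.70, k4 = 0.11 s⁻¹)

* the concentration of nucleophile at which the part of the electrophile that has reacted at 10 s is just 95%, in mM

- acid set free is meant together with its idle adduct
- the amount of nucleophile is what is sought; it is there from the start
- what has gone from electrophile into another species counts as reacted, even if it can come back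
- run time (flask): 10 s

We replace the curve of free nucleophile by its mean, and the electrophile then falls in pseudo-first-order fashion. Here 46.1 mM is the required mean free nucleophile, the logarithm of charged over remaining electrophile divided by rate constant and time, and it is more than the electrophile charge. Each reacted electrophile costs two nucleophiles, one in the step and one as protonated nucleophile, because acid set free binds nucleophile far more strongly than it binds electrophile. So 9.50 mM leaves the charge, and we count it as gone from the start. The rest relaxes towards a free share of 58.8%, with a half-life of 2.59 s that is shorter than the run. The early excess over balance, averaged over the run with the forward and back rates of the dormant step added, lifts the mean free share to 74.2%. Our charge for this flask is therefore 71.6 mM.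

Take a neighbouring flask with 80.0% of that nucleophile. Its loss to acid stays nearly the same, so its mean drops to 35.5 mM, less than the charge alone would suggest, and it ends near 90.0% reacted.

The forecast puts the charge at 70.7 mM, holding that “Each reaction therefore uses two nucleophiles”. The simulation gives 70.5 mM.

In this flask, half of the electrophile step's turnover was done by 1.58 s, and half of the turnover towards dormant form by 2.11 s. Free nucleophile stood at 85.7% of the charge at 1.00 s, then 60.7% at 5.00 s and 52.8% at 10.0 s. The required mean of 46.1 mM is 65.4% of this charge, less than the share free at 1.00 s and more than the share free at 5.00 s. The neighbouring flask, with 80.0% of this charge, reached 90.5%, which by the same rule read backwards means a mean free nucleophile of 36.2 mM.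

The numbers of this flask belong to no real substance; the rest is arithmetic.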